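Retrosynthetic overview (target numbered as 2-oxaspiro[4.5]decane: C1 lactone CH–O, C4 lactone CH2, C5 spiro carbon, C6 ketone, C9 CH–OAc):
1. C9 acetate ⇐ selective acetylation of the diol obtained by one fluoride desilylation.
2. Lactone ring (second and last ring) ⇐ C4–C5 bond: the ketone α-carbon C5, as the lithium-chelated β-oxido enolate of an anti-aldol, attacks the acetate α-carbon C4, made electrophilic in methyl bromoacetate (an α-acyl cation, i.e. ester enolonium, equivalent). The aldolate oxygen then closes the lactone.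
3. anti-Aldol ⇐ C1–C5 bond by a boron aldol of (S)-4-silyloxycyclohex-2-enone with the C10 side-chain enal.
4. Six-membered ring (present from the start) ⇐ cyclohexa-1,3-diene by singlet-oxygen cycloaddition and enantioselective Kornblum–DeLaMare rearrangement; the enal ⇐ geraniol by Schenck ene reaction and MnO2 oxidation.

Assumption: the quinidine-derived catalyst of step 2 is taken to give the S alcohol; if the sense is the opposite, its quinine-derived pseudo-enantiomer is used in its place.

Step 1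
Reactants: 1 cyclohexa-1,3-diene
Product: 2 (1R,4S)-2,3-dioxabicyclo[2.2.2]oct-5-ene (meso endoperoxide)
Conditions: O2, 5,10,15,20-tetraphenylporphyrin (cat.), hν (visible), CH2Cl2, 0 °C
Reagents that add atoms: dioxygen, O=O
Why: singlet-oxygen [4+2] cycloaddition (photooxygenation) to the s-cis diene gives the meso bicyclic endoperoxide; no stereocentre of the target is set yet.

Step 2
Reactants: 2 (1R,4S)-2,3-dioxabicyclo[2.2.2]oct-5-ene
Product: 3 (S)-4-hydroxycyclohex-2-en-1-one
Conditions: (9S)-6′-hydroxycinchonan-9-yl acetate (O-acetylcupreidine, 10 mol%), CH2Cl2, 23 °C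
Reagents that add atoms: none
Why: enantioselective Kornblum–DeLaMare rearrangement, in which the chiral cinchona base removes one of the two enantiotopic bridgehead hydrogens with E1cB-type O–O cleavage, gives the γ-hydroxy enone and sets the carbinol centre (C9 of the target, S).

Step 3
Reactants: 3 (S)-4-hydroxycyclohex-2-en-1-one
Product: 4 (S)-4-(tert-butyldimethylsilyloxy)cyclohex-2-en-1-one
Conditions: TBSCl, imidazole, DMF, 23 °C
Reagents that add atoms: tert-butyldimethylsilyl chloride (TBSCl), CC(C)(C)[Si](C)(C)Cl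
Why: standard silyl ether formation masks the secondary alcohol for the two enolate steps and provides the bulky group that later directs both C–C bond formations to the opposite ring face.

Step 4
Reactants: 5 geraniol, (2E)-3,7-dimethylocta-2,6-dien-1-ol
Product: 7 (2E,5E)-3,7-dimethylocta-2,5-diene-1,7-diol, via tertiary allylic hydroperoxide 6 (not isolated)
Conditions: O2, 5,10,15,20-tetraphenylporphyrin (cat.), hν, CH2Cl2, 0 °C; then PPh3, 0 to 23 °C
Reagents that add atoms: dioxygen, O=O
Why: Schenck ene reaction of singlet oxygen at the more electron-rich 6,7-alkene gives the tertiary allylic hydroperoxide with a new E-alkene (about 1:1 with the secondary regioisomer, which is removed by chromatography), and PPh3 reduces the O–O bond to the alcohol.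

Step 5
Reactants: 7 (2E,5E)-3,7-dimethylocta-2,5-diene-1,7-diol
Product: 8 (2E,5E)-7-hydroxy-3,7-dimethylocta-2,5-dienal
Conditions: MnO2 (activated, excess), CH2Cl2, 23 °C
Reagents that add atoms: none
Why: chemoselective MnO2 oxidation of the primary allylic alcohol gives the enal without E/Z isomerisation; the tertiary alcohol cannot be oxidised.

Step 6
Reactants: 8 (2E,5E)-7-hydroxy-3,7-dimethylocta-2,5-dienal
Product: 9 (2E,5E)-3,7-dimethyl-7-(triethylsilyloxy)octa-2,5-dienal
Conditions: TESOTf, 2,6-lutidine, CH2Cl2, −78 °C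
Reagents that add atoms: triethylsilyl trifluoromethanesulfonate (TESOTf), CC[Si](CC)(CC)OS(=O)(=O)C(F)(F)F
Why: silyl triflate/lutidine silylation of the hindered tertiary alcohol at low temperature leaves the enal untouched and removes the only acidic proton before the enolate steps.

Step 7
Reactants: 4 (S)-4-(tert-butyldimethylsilyloxy)cyclohex-2-en-1-one; 9 (2E,5E)-3,7-dimethyl-7-(triethylsilyloxy)octa-2,5-dienal
Product: 12 (4S,6R)-4-(tert-butyldimethylsilyloxy)-6-[(1R,2E,5E)-1-hydroxy-3,7-dimethyl-7-(triethylsilyloxy)octa-2,5-dien-1-yl]cyclohex-2-en-1-one, via dicyclohexylboron dienolate 10 (not isolated), via dicyclohexylboron aldolate 11 (not isolated)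
Conditions: (c-C6H11)2BCl, Et3N, Et2O, −78 to 0 °C; 9, −78 °C; then MeOH, pH 7 buffer, H2O2, 0 °C
Reagents that add atoms: none
Why: anti-selective boron aldol reaction, in which the ring-fixed E dienolborinate adds to the aldehyde through a Zimmerman–Traxler chair on the ring face opposite the silyloxy group, sets C1 of the target (R) and a temporary 6R centre that is re-set in step 8.

Step 8
Reactants: 12 (4S,6R)-4-(tert-butyldimethylsilyloxy)-6-[(1R,2E,5E)-1-hydroxy-3,7-dimethyl-7-(triethylsilyloxy)octa-2,5-dien-1-yl]cyclohex-2-en-1-one; 13 methyl bromoacetate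
Product: 16 (1R,5R,9S)-9-(tert-butyldimethylsilyloxy)-1-[(1E,4E)-2,6-dimethyl-6-(triethylsilyloxy)hepta-1,4-dien-1-yl]-2-oxaspiro[4.5]dec-7-ene-3,6-dione, via dilithium oxido dienolate 14 (not isolated), via lithium alkoxide methyl ester 15 (not isolated)
Conditions: LiN(iPr)2 (2.4 equiv), THF, −78 to −45 °C; 13 (3 equiv), −78 to 0 °C; aq. NH4Cl
Reagents that add atoms: none
Why: Proposed new method: the first equivalent of LiN(iPr)2 gives the lithium aldolate and the second removes the ring α-hydrogen (the resulting dianion cannot undergo retro-aldol cleavage), forming the Li-bridged six-membered β-oxido dienolate 14, in which the dienyl group on the carbinol carbon covers one face; the ketone α-carbon attacks the acetate α-carbon of 13, electrophilic through its bromide (α-acyl cation equivalent), from the open face, which is also the face opposite the silyloxy group (matched), so two α-carbonyl carbons are joined into the 1,4-dicarbonyl unit and the quaternary C5 (R) is set; the γ-alkoxide 15 then closes onto the methyl ester (5-exo-trig transesterification) to the lactone; closest known reaction type: Fráter–Seebach anti-alkylation of β-hydroxy ester dianions, combined with haloacetate alkylation of ketone enolates.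

Step 9
Reactants: 16 (1R,5R,9S)-9-(tert-butyldimethylsilyloxy)-1-[(1E,4E)-2,6-dimethyl-6-(triethylsilyloxy)hepta-1,4-dien-1-yl]-2-oxaspiro[4.5]dec-7-ene-3,6-dione
Product: 17 (1R,5R,9S)-9-hydroxy-1-[(1E,4E)-6-hydroxy-2,6-dimethylhepta-1,4-dien-1-yl]-2-oxaspiro[4.5]dec-7-ene-3,6-dione
Conditions: Bu4NF, AcOH (1:1), THF, 0 to 23 °C
Reagents that add atoms: none
Why: fluoride desilylation buffered with acetic acid cleaves both silyl ethers without opening the lactone or enolising the γ-hydroxy enone, so no stereocentre is touched.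

Step 10
Reactants: 17 (1R,5R,9S)-9-hydroxy-1-[(1E,4E)-6-hydroxy-2,6-dimethylhepta-1,4-dien-1-yl]-2-oxaspiro[4.5]dec-7-ene-3,6-dione
Product: 18 the target, (1R,5R,9S)-1-[(1E,4E)-6-hydroxy-2,6-dimethylhepta-1,4-dien-1-yl]-3,6-dioxo-2-oxaspiro[4.5]dec-7-en-9-yl acetate
Conditions: Ac2O, pyridine, 4-(dimethylamino)pyridine (cat.), CH2Cl2, 0 °C
Reagents that add atoms: acetic anhydride, CC(=O)OC(C)=O
Why: nucleophile-catalysed acetylation is selective for the secondary allylic alcohol over the hindered tertiary alcohol at 0 °C and gives the target with the three stereocentres set in steps 2, 7 and 8.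

Compound list
1 | cyclohexa-1,3-diene | C1=CC=CCC1 | starting material
2 | (1R,4S)-2,3-dioxabicyclo[2.2.2]oct-5-ene (meso endoperoxide) | C1C[C@H]2C=C[C@@H]1OO2 | intermediate
3 | (S)-4-hydroxycyclohex-2-en-1-one | O[C@@H]1C=CC(=O)CC1 | intermediate
4 | (S)-4-(tert-butyldimethylsilyloxy)cyclohex-2-en-1-one | CC(C)(C)[Si](C)(C)O[C@@H]1C=CC(=O)CC1 | intermediate
5 | geraniol, (2E)-3,7-dimethylocta-2,6-dien-1-ol | CC(C)=CCC/C(C)=C/CO | starting material
6 | (2E,5E)-7-hydroperoxy-3,7-dimethylocta-2,5-dien-1-ol | OC/C=C(\C)C/C=C/C(C)(C)OO | intermediate (not isolated)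
7 | (2E,5E)-3,7-dimethylocta-2,5-diene-1,7-diol | OC/C=C(\C)C/C=C/C(C)(C)O | intermediate
8 | (2E,5E)-7-hydroxy-3,7-dimethylocta-2,5-dienal | O=C/C=C(\C)C/C=C/C(C)(C)O | intermediate
9 | (2E,5E)-3,7-dimethyl-7-(triethylsilyloxy)octa-2,5-dienal | O=C/C=C(\C)C/C=C/C(C)(C)O[Si](CC)(CC)CC | intermediate
10 | dicyclohexyl{[(4S)-4-(tert-butyldimethylsilyloxy)cyclohexa-1,5-dien-1-yl]oxy}borane (boron dienolate of 4) | CC(C)(C)[Si](C)(C)O[C@@H]1C=CC(OB(C2CCCCC2)C2CCCCC2)=CC1 | intermediate (not isolated)
11 | O-dicyclohexylboryl derivative (boron aldolate) of 12 | CC(C)(C)[Si](C)(C)O[C@@H]1C=CC(=O)[C@@H]([C@H](OB(C2CCCCC2)C2CCCCC2)/C=C(\C)C/C=C/C(C)(C)O[Si](CC)(CC)CC)C1 | intermediate (not isolated)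
12 | (4S,6R)-4-(tert-butyldimethylsilyloxy)-6-[(1R,2E,5E)-1-hydroxy-3,7-dimethyl-7-(triethylsilyloxy)octa-2,5-dien-1-yl]cyclohex-2-en-1-one (anti-aldol, trans to the silyloxy group) | CC(C)(C)[Si](C)(C)O[C@@H]1C=CC(=O)[C@@H]([C@H](O)/C=C(\C)C/C=C/C(C)(C)O[Si](CC)(CC)CC)C1 | intermediate
13 | methyl bromoacetate | COC(=O)CBr | starting material
14 | dilithium salt of 12 deprotonated at the hydroxyl group and at ring C6 (chelated β-oxido dienolate) | [Li+].[Li+].CC(C)(C)[Si](C)(C)O[C@@H]1C=CC([O-])=C([C@H]([O-])/C=C(\C)C/C=C/C(C)(C)O[Si](CC)(CC)CC)C1 | intermediate (not isolated)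
15 | lithium alkoxide of methyl 2-[(1R,5S)-5-(tert-butyldimethylsilyloxy)-1-[(1R,2E,5E)-1-hydroxy-3,7-dimethyl-7-(triethylsilyloxy)octa-2,5-dien-1-yl]-2-oxocyclohex-3-en-1-yl]acetate | [Li+].CC(C)(C)[Si](C)(C)O[C@@H]1C=CC(=O)[C@](CC(=O)OC)([C@H]([O-])/C=C(\C)C/C=C/C(C)(C)O[Si](CC)(CC)CC)C1 | intermediate (not isolated)
16 | (1R,5R,9S)-9-(tert-butyldimethylsilyloxy)-1-[(1E,4E)-2,6-dimethyl-6-(triethylsilyloxy)hepta-1,4-dien-1-yl]-2-oxaspiro[4.5]dec-7-ene-3,6-dione | CC(C)(C)[Si](C)(C)O[C@@H]1C=CC(=O)[C@@]2(CC(=O)O[C@@H]2/C=C(\C)C/C=C/C(C)(C)O[Si](CC)(CC)CC)C1 | intermediate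
17 | (1R,5R,9S)-9-hydroxy-1-[(1E,4E)-6-hydroxy-2,6-dimethylhepta-1,4-dien-1-yl]-2-oxaspiro[4.5]dec-7-ene-3,6-dione | O[C@@H]1C=CC(=O)[C@@]2(CC(=O)O[C@@H]2/C=C(\C)C/C=C/C(C)(C)O)C1 | intermediate
18 | the target miliusane, (1R,5R,9S)-1-[(1E,4E)-6-hydroxy-2,6-dimethylhepta-1,4-dien-1-yl]-3,6-dioxo-2-oxaspiro[4.5]dec-7-en-9-yl acetate | CC(=O)O[C@@H]1C=CC(=O)[C@@]2(CC(=O)O[C@@H]2/C=C(\C)C/C=C/C(C)(C)O)C1 | target

Total step count: 10 steps. Longest linear sequence: 7 steps (1, 2, 3, 7, 8, 9, 10; the branch 4, 5, 6, 7, 8, 9, 10 is equally long).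

Steps most likely to fail

Step 8. The second deprotonation must outrun retro-aldol cleavage of the mono-lithium aldolate. The hindered dienolate must then attack the CH2 of 13 and not its ester carbonyl, and alkoxide 15 must lactonise before it fragments. The fallback sets out from 12 and comes back at 16. Dianion 14 is formed as in step 8 but is alkylated with bromoacetonitrile, which has no carbonyl group to divert the alkoxide or the amide base. This gives the lithium γ-oxido nitrile F1 in the flask. On warming to 0 °C its alkoxide adds to the nitrile (Pinner-type 5-exo-dig closure) to give the cyclic imidate F2. F2 is hydrolysed with aqueous AcOH/NaOAc (pH 4–5) in THF to lactone 16, where the route continues with step 9.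

Step 2. The enantioselectivity of the catalytic rearrangement on this small bicyclic peroxide, and its sense, may fall short. The fallback sets out from 2 and comes back at 3. Et3N in CH2Cl2 gives racemic 4-hydroxycyclohex-2-en-1-one F3 by the uncatalysed-in-the-chiral-sense Kornblum–DeLaMare rearrangement. A kinetic resolution with the lipase of Burkholderia cepacia and vinyl acetate then acetylates the R alcohol to (R)-4-oxocyclohex-2-en-1-yl acetate F4. The unreacted S alcohol 3 is recovered (at most 50%) and enters step 3.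

Step 4. The ene reaction gives the tertiary and secondary hydroperoxides in about equal amounts, and the allylic-alcohol alkene of geraniol can also react, so the yield of 7 may be low. The fallback sets out from 5 and comes back at 7, and fixes the regiochemistry by a selenium route. Geraniol is acetylated (Ac2O, pyridine) to geranyl acetate F5. mCPBA in CH2Cl2 at 0 °C epoxidises the electron-rich 6,7-alkene to racemic 6,7-epoxygeranyl acetate F6. PhSeSePh/NaBH4 in EtOH opens the epoxide at the secondary carbon to the hydroxy selenide F7. H2O2 oxidises F7 to the selenoxide F8, whose syn-elimination can only run away from the carbinol carbon and gives (2E,5E)-7-hydroxy-3,7-dimethylocta-2,5-dien-1-yl acetate F9. K2CO3 in MeOH removes the acetate to give diol 7, which enters step 5.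

Further compounds
F1 | step 8 | lithium alkoxide of 2-[(1S,5S)-5-(tert-butyldimethylsilyloxy)-1-[(1R,2E,5E)-1-hydroxy-3,7-dimethyl-7-(triethylsilyloxy)octa-2,5-dien-1-yl]-2-oxocyclohex-3-en-1-yl]acetonitrile (not isolated) | [Li+].CC(C)(C)[Si](C)(C)O[C@@H]1C=CC(=O)[C@](CC#N)([C@H]([O-])/C=C(\C)C/C=C/C(C)(C)O[Si](CC)(CC)CC)C1
F2 | step 8 | (1R,5R,9S)-9-(tert-butyldimethylsilyloxy)-1-[(1E,4E)-2,6-dimethyl-6-(triethylsilyloxy)hepta-1,4-dien-1-yl]-3-imino-2-oxaspiro[4.5]dec-7-en-6-one (cyclic imidate) | CC(C)(C)[Si](C)(C)O[C@@H]1C=CC(=O)[C@@]2(CC(=N)O[C@@H]2/C=C(\C)C/C=C/C(C)(C)O[Si](CC)(CC)CC)C1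
F3 | step 2 | racemic 4-hydroxycyclohex-2-en-1-one | OC1C=CC(=O)CC1
F4 | step 2 | (R)-4-oxocyclohex-2-en-1-yl acetate | CC(=O)O[C@H]1C=CC(=O)CC1
F5 | step 4 | geranyl acetate, (2E)-3,7-dimethylocta-2,6-dien-1-yl acetate | CC(=O)OC/C=C(\C)CCC=C(C)C
F6 | step 4 | racemic (2E)-5-(3,3-dimethyloxiran-2-yl)-3-methylpent-2-en-1-yl acetate (6,7-epoxygeranyl acetate) | CC(=O)OC/C=C(\C)CCC1OC1(C)C
F7 | step 4 | racemic (2E)-7-hydroxy-3,7-dimethyl-6-(phenylselanyl)oct-2-en-1-yl acetate | CC(=O)OC/C=C(\C)CCC([Se]c1ccccc1)C(C)(C)O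
F8 | step 4 | selenoxide of F7, (2E)-7-hydroxy-3,7-dimethyl-6-(phenylseleninyl)oct-2-en-1-yl acetate (not isolated) | CC(=O)OC/C=C(\C)CCC([Se](=O)c1ccccc1)C(C)(C)O
F9 | step 4 | (2E,5E)-7-hydroxy-3,7-dimethylocta-2,5-dien-1-yl acetate | CC(=O)OC/C=C(\C)C/C=C/C(C)(C)O
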